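| flask | electrophile | nucleophile | buffer base | buffer acid | remark | time |
|---|---|---|---|---|---|---|
| Saturday's | 0.10 M | 1.1 equiv | 2 equiv | 0.30 equiv | the very flask that is asked about, followed so far |  |
| Friday's | 0.10 M | 1.1 equiv | 2 equiv | 0.45 equiv | run made earlier |  |
| flask | 0.10 M | 1.10 equiv | 2.00 equiv | 0.300 equiv |  | 80 min |

- Saturday's (time / min: electrophile / %, target / %): 2.00: 97, 2; 6.00: 95, 3; 12.0: 91, 10; 15.0: 89, 14; 25.0: 85, 18; 30.0: 77, 19; 40.0: 74, 24
- Friday's (time / min: electrophile / %, target / %): 5.00: 93, 4; 6.00: 96, 4; 10.0: 91, 8; 15.0: 90, 9; 25.0: 83, 19; 40.0: 76, 23; 60.0: 65, 34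

(readings scatter by 1.5 percentage points)

1. part of the electrophile that has reacted at 80 min
2. pH of the solution at 80 min

- acid is the free proton; pH is minus the decimal logarithm of its molar concentration
- for target the crystals are counted in
- as a solid, counted per litre of solution: crystals
- reactions considered so far: electrophile + nucleophile -> acid + target + leaving group; protonated nucleophile <-> nucleophile + acid; buffer acid <-> buffer base + acid; crystals <-> target
- the earlier runs do not show the pH; that part of a forecast is a guess

**The trap.** Pseudo-first-order thinking failed here: the electrophile, the limiting reagent, met 1.10 equiv of nucleophile, so [nucleophile] fell nearly in step with [electrophile]. The two make target, leaving group and acid, and the buffer base takes up acid.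

**What mattered.** At 40.0 min, Saturday's flask with 0.30 equiv of buffer acid and Friday's with 0.45 equiv read 74% and 76% electrophile. That gap of 2 percentage points sat beside a scatter of 1.5 points per reading, so I gave buffer acid little weight. The pH hung on the buffer's pK, which no run shows. Conversion hung on the rate constant, so I read that carefully.

**The number.** Averaging electrophile loss and target gain, Saturday's flask read 25.0% after 40.0 min, Friday's 34.5% after 60.0 min. For a rate k[electrophile][nucleophile], with the charged nucleophile counted as free, the natural logarithm of [nucleophile]/[electrophile] climbs straight in time, at k times the difference of the charges. Saturday's reading gave 0.0746 M⁻¹ min⁻¹ and Friday's 0.0780 M⁻¹ min⁻¹. I carried their mean, k = 0.0763 M⁻¹ min⁻¹, the rate divided by [electrophile][nucleophile]. For 80 min it gave 40.9%; k divided by 2 gave 25.4%, multiplied by 2 gave 58.8%. Counting the acid made as buffer acid, I put the pH 0.351 above the unseen pK.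

**The forecast.** It said 41% and pH 5.5, the latter by “A guess near 5 gives a pH of about 5.5”.

**The flask.** It gave 40.1% and pH 8.92: conversion agreed, pH parted.

    electrophile + nucleophile → acid + target + leaving group (k = 0.0800 M⁻¹ min⁻¹)
    protonated nucleophile ⇌ nucleophile + acid, settled at all times (K = 1.00 × 10⁻⁸ M)
    buffer acid ⇌ buffer base + acid, settled at all times (K = 3.20 × 10⁻⁹ M)
    crystals ⇌ target, rate k4*(cs4 - [target]) while solid is left; crystals form when [target] > cs4 (solubility = 1.50 mM, k = 0.130 min⁻¹)

**Slow clock.** At 80.0 min in the asked flask, the electrophile's half-life by the path from electrophile and nucleophile to target was 140 min, longer than the 80 min elapsed, and 59.9% of the electrophile charged stood unreacted. With nucleophile at 56.7% of its charge, k gives 146 min there.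

**Second flask.** For the neighbour with 1.90 equiv of nucleophile, k gave 60.7% reacted at 80 min; the computed neighbour gave 59.3%.

Readings and results were generated by integration on assumed constants.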